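**Retrosynthetic overview**

1. The strategy rests on the imidazoline C4 stereocentre, which carries indole C3, ring nitrogen N3 and the C5H2–N1 unit. If N3 is written as a carboxyl group, C4 becomes the nucleophilic α-carbon of an indole-3-acetic acid and C5 a one-carbon aminomethyl electrophile.
2. Target ⇐ C2 bromination of the indole, N-detosylation and urea-to-guanidine exchange ⇐ (4R)-4-indolylimidazolidin-2-one.
3. Imidazolidinone ring (the only ring made, closed at N1–C2 after the stereocentre is set) ⇐ Curtius rearrangement of a β-(Cbz-amino) acid with retention, the isocyanate being captured by the carbamate N–H.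
4. C4–C5 bond and the stereocentre ⇐ aminomethylation of the TiCl4 enolate of the (S)-4-benzyloxazolidinone imide of 5-bromo-1-tosylindole-3-acetic acid by the N-acyliminium ion from benzyl N-(methoxymethyl)carbamate.
5. The indole nucleus is bought; starting materials are 5-bromoindole-3-acetic acid, (S)-4-benzyl-2-oxazolidinone and benzyl carbamate.

Key step: step 5

Assumption: the target is delivered as the neutral guanidine drawn; it and its two guanidine precursors are basic and would be stored as salts where convenient, which does not change the route. Ts = 4-methylbenzenesulfonyl.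

**Step 1**
Reactants: 1 5-bromoindole-3-acetic acid
Product: 3 2-[5-bromo-1-(4-methylbenzenesulfonyl)indol-3-yl]acetic acid, via dilithio dianion 2 (not isolated)
Conditions: LiN(SiMe3)2 (2.2 equiv), THF, −78 °C; TsCl (1.1 equiv), −78 → 0 °C; aq. HCl
Reagents that add atoms: 4-methylbenzenesulfonyl chloride, Cc1ccc(cc1)S(Cl)(=O)=O
Why: N-sulfonylation of an indolyl anion: in the carboxylate–indolide dianion the nitrogen is the more nucleophilic site toward the sulfonyl chloride at low temperature, any carboxylic–sulfonic anhydride reverts to the acid on aqueous work-up, and the non-nucleophilic amide base leaves the aryl bromide alone.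

**Step 2**
Reactants: 3 2-[5-bromo-1-tosylindol-3-yl]acetic acid; 4 (S)-4-benzyl-1,3-oxazolidin-2-one
Product: 6 (4S)-4-benzyl-3-{2-[5-bromo-1-tosylindol-3-yl]acetyl}-1,3-oxazolidin-2-one, via mixed pivalic anhydride 5 (not isolated)
Conditions: PivCl, Et3N, THF, −20 °C; then LiCl, 4, −20 °C → rt
Reagents that add atoms: none
Why: N-acylation of an oxazolidinone through a mixed pivalic anhydride under LiCl/Et3N activation, in which the oxazolidinone attacks the unhindered arylacetyl carbonyl and no strong base touches the acidic arylacetyl CH2 or the sulfonamide.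

**Step 3**
Reactants: 7 benzyl carbamate
Product: 8 benzyl N-(hydroxymethyl)carbamate
Conditions: 37% aq. CH2O, K2CO3 (cat.), H2O, 60 °C → rt
Reagents that add atoms: formaldehyde, C=O
Why: Base-catalysed N-hydroxymethylation of a carbamate by formaldehyde, with the hemiaminal expected to crystallise from water.

**Step 4**
Reactants: 8 benzyl N-(hydroxymethyl)carbamate
Product: 9 benzyl N-(methoxymethyl)carbamate
Conditions: MeOH, TsOH·H2O (cat.), rt
Reagents that add atoms: methanol, CO
Why: Acid-catalysed N,O-acetal formation, the hemiaminal hydroxyl being exchanged for methoxyl through the N-acyliminium ion with methanol as solvent.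

**Step 5**
Reactants: 6 (4S)-4-benzyl-3-{2-[5-bromo-1-tosylindol-3-yl]acetyl}-1,3-oxazolidin-2-one; 9 benzyl N-(methoxymethyl)carbamate
Product: 12 benzyl N-[(2R)-3-[(4S)-4-benzyl-2-oxo-1,3-oxazolidin-3-yl]-2-(5-bromo-1-tosylindol-3-yl)-3-oxopropyl]carbamate, via trichlorotitanium Z-enolate 10 (not isolated), via benzyl N-methylidenecarbamate 11 (not isolated)
Conditions: TiCl4 (1.05 equiv), CH2Cl2, 0 °C; i-Pr2NEt (1.1 equiv), 0 °C; then 9 (1.3 equiv), TiCl4 (1.05 equiv), 0 °C; aq. NH4Cl
Reagents that add atoms: none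
Why: TiCl4 and i-Pr2NEt soft-enolise the imide to the chelated Z-enolate 10, in which titanium bridges the enolate and oxazolidinone oxygens, while the second equivalent of TiCl4 ionises the N,O-acetal 9 to the N-acyliminium ion (drawn as 11), and the enolate carbon adds to its CH2 to form the bond that becomes C4–C5 of the ring. The closest known reaction is the titanium enolate aminomethylation of N-acyl oxazolidinones with carbamate N,O-acetals that is used for α-substituted β-amino acids, an auxiliary-controlled Mannich reaction. No ring is closed in this step. The one new stereocentre is controlled by the 4-benzyl group of the auxiliary, which blocks one face of the chelated Z-enolate so that the iminium carbon adds to the other face and the 2R configuration should result, any minor diastereomer being removable at this crystalline imide stage. The step needs C-alkylation of the enolate in preference to amidoalkylation of the indole, and it needs the acidic α-aryl hydrogen of the product to stay in place; the electron-withdrawing N-tosyl group switches the indole off as a nucleophile, and A(1,3) strain in the product imide keeps its α-C–H out of alignment with the carbonyl, so re-enolisation by the weak amine base should be slow.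

**Step 6**
Reactants: 12 benzyl N-[(2R)-3-[(4S)-4-benzyl-2-oxo-1,3-oxazolidin-3-yl]-2-(5-bromo-1-tosylindol-3-yl)-3-oxopropyl]carbamate
Product: 14 (2R)-3-{[(benzyloxy)carbonyl]amino}-2-(5-bromo-1-tosylindol-3-yl)propanoic acid, via peroxy acid 13 (not isolated)
Conditions: LiOH·H2O, 30% H2O2, THF/H2O (3:1), 0 °C; aq. Na2SO3; aq. HCl to pH 2
Reagents that add atoms: hydrogen peroxide, OO
Why: LiOOH cleavage of the auxiliary: hydroperoxide attacks the exocyclic imide carbonyl selectively but is too weakly basic to enolise the α-aryl centre at 0 °C, sulfite then reduces the peroxy acid, and carbamate and sulfonamide should survive the short cold exposure.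

**Step 7**
Reactants: 14 (2R)-3-{[(benzyloxy)carbonyl]amino}-2-(5-bromo-1-tosylindol-3-yl)propanoic acid
Product: 17 benzyl (4R)-4-(5-bromo-1-tosylindol-3-yl)-2-oxoimidazolidine-1-carboxylate, via acyl azide 15 (not isolated), via isocyanate 16 (not isolated)
Conditions: (PhO)2P(O)N3, Et3N, toluene, rt then 80 °C
Reagents that add atoms: diphenylphosphoryl azide, [N-]=[N+]=NP(=O)(Oc1ccccc1)Oc1ccccc1
Why: Curtius rearrangement through the acyl azide, in which the stereogenic carbon migrates to nitrogen with retention and the isocyanate is captured by the carbamate N–H in a 5-exo closure to the N-acyl cyclic urea (the closure known from Hofmann and Curtius reactions of N-carbamoyl β-amino acids), so that the R centre now carries N3 and has no acidic hydrogen left.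

**Step 8**
Reactants: 17 benzyl (4R)-4-(5-bromo-1-tosylindol-3-yl)-2-oxoimidazolidine-1-carboxylate
Product: 18 (4R)-4-(5-bromo-1-tosylindol-3-yl)imidazolidin-2-one
Conditions: 33% HBr in AcOH, CH2Cl2, rt; aq. NaHCO3
Reagents that add atoms: none
Why: Acidolysis of the benzyl carbamate (bromide attack at the benzylic carbon, then decarboxylation) is chosen over hydrogenolysis so that the aryl bromide is not reduced, and the urea, the sulfonamide and the C4 centre should be inert to HBr/AcOH at room temperature.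

**Step 9**
Reactants: 18 (4R)-4-(5-bromo-1-tosylindol-3-yl)imidazolidin-2-one
Product: 20 (4R)-4-(5-bromo-1-tosylindol-3-yl)-4,5-dihydro-1H-imidazol-2-amine, via O-ethylisouronium tetrafluoroborate 19 (not isolated)
Conditions: Et3OBF4, CH2Cl2, rt; then 7 M NH3 in MeOH, sealed tube, 50 °C; aq. NaOH
Reagents that add atoms: ammonia, N
Why: O-Alkylation of the urea by Meerwein's salt gives an isouronium ion that ammonia attacks at C2 with loss of ethanol (the isourea route to guanidines), and the N-tosyl group is kept on so that the indole cannot ionise the C4–N3 bond while the ring carries a leaving group.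

**Step 10**
Reactants: 20 (4R)-4-(5-bromo-1-tosylindol-3-yl)-4,5-dihydro-1H-imidazol-2-amine
Product: 21 (4R)-4-(5-bromo-1H-indol-3-yl)-4,5-dihydro-1H-imidazol-2-amine
Conditions: 2 M aq. NaOH, 1,4-dioxane, 70 °C
Reagents that add atoms: none
Why: Nucleophilic N-desulfonylation, hydroxide attacking sulfur and expelling the 5-bromoindolide, run without an alcohol so that no alkyl sulfonate forms that could alkylate the free guanidine.

**Step 11**
Reactants: 21 (4R)-4-(5-bromo-1H-indol-3-yl)-4,5-dihydro-1H-imidazol-2-amine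
Product: 22 (4R)-4-(2,5-dibromo-1H-indol-3-yl)-4,5-dihydro-1H-imidazol-2-amine
Conditions: NBS (1.0 equiv), anhydrous AcOH, rt, dark, N2; then cold aq. NaOH
Reagents that add atoms: N-bromosuccinimide, BrN1C(=O)CCC1=O
Why: Electrophilic bromination of a 3-substituted indole at C2 by NBS in anhydrous acetic acid, where the guanidine is fully protonated and so is neither oxidised nor able to add to the indole, the absence of water avoids oxindole formation, and C4 is not touched.

**Compound list**

1 | 5-bromoindole-3-acetic acid | OC(=O)Cc1c[nH]c2ccc(Br)cc12 | starting material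
2 | dilithium 2-(5-bromoindol-1-id-3-yl)acetate | [Li+].[Li+].[O-]C(=O)Cc1c[n-]c2ccc(Br)cc12 | intermediate
3 | 2-[5-bromo-1-(4-methylbenzenesulfonyl)indol-3-yl]acetic acid | OC(=O)Cc1cn(S(=O)(=O)c2ccc(C)cc2)c2ccc(Br)cc12 | intermediate
4 | (S)-4-benzyl-1,3-oxazolidin-2-one | O=C1N[C@@H](Cc2ccccc2)CO1 | starting material
5 | 2-[5-bromo-1-tosylindol-3-yl]acetic 2,2-dimethylpropanoic anhydride | CC(C)(C)C(=O)OC(=O)Cc1cn(S(=O)(=O)c2ccc(C)cc2)c2ccc(Br)cc12 | intermediate
6 | (4S)-4-benzyl-3-{2-[5-bromo-1-tosylindol-3-yl]acetyl}-1,3-oxazolidin-2-one | O=C(Cc1cn(S(=O)(=O)c2ccc(C)cc2)c2ccc(Br)cc12)N1[C@@H](Cc2ccccc2)COC1=O | intermediate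
7 | benzyl carbamate | NC(=O)OCc1ccccc1 | starting material
8 | benzyl N-(hydroxymethyl)carbamate | OCNC(=O)OCc1ccccc1 | intermediate
9 | benzyl N-(methoxymethyl)carbamate | COCNC(=O)OCc1ccccc1 | intermediate
10 | trichlorotitanium (Z)-enolate of 6 | Cl[Ti](Cl)(Cl)O/C(=C\c1cn(S(=O)(=O)c2ccc(C)cc2)c2ccc(Br)cc12)N1[C@@H](Cc2ccccc2)COC1=O | intermediate
11 | benzyl N-methylidenecarbamate (titanium-bound N-acyliminium equivalent) | C=NC(=O)OCc1ccccc1 | intermediate
12 | benzyl N-[(2R)-3-[(4S)-4-benzyl-2-oxo-1,3-oxazolidin-3-yl]-2-(5-bromo-1-tosylindol-3-yl)-3-oxopropyl]carbamate | O=C(N1[C@@H](Cc2ccccc2)COC1=O)[C@H](c1cn(S(=O)(=O)c2ccc(C)cc2)c2ccc(Br)cc12)CNC(=O)OCc1ccccc1 | intermediate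
13 | (2R)-3-{[(benzyloxy)carbonyl]amino}-2-(5-bromo-1-tosylindol-3-yl)propaneperoxoic acid | OOC(=O)[C@H](c1cn(S(=O)(=O)c2ccc(C)cc2)c2ccc(Br)cc12)CNC(=O)OCc1ccccc1 | intermediate
14 | (2R)-3-{[(benzyloxy)carbonyl]amino}-2-(5-bromo-1-tosylindol-3-yl)propanoic acid | OC(=O)[C@H](c1cn(S(=O)(=O)c2ccc(C)cc2)c2ccc(Br)cc12)CNC(=O)OCc1ccccc1 | intermediate
15 | (2R)-3-{[(benzyloxy)carbonyl]amino}-2-(5-bromo-1-tosylindol-3-yl)propanoyl azide | [N-]=[N+]=NC(=O)[C@H](c1cn(S(=O)(=O)c2ccc(C)cc2)c2ccc(Br)cc12)CNC(=O)OCc1ccccc1 | intermediate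
16 | benzyl N-[(2R)-2-(5-bromo-1-tosylindol-3-yl)-2-isocyanatoethyl]carbamate | O=C=N[C@H](c1cn(S(=O)(=O)c2ccc(C)cc2)c2ccc(Br)cc12)CNC(=O)OCc1ccccc1 | intermediate
17 | benzyl (4R)-4-(5-bromo-1-tosylindol-3-yl)-2-oxoimidazolidine-1-carboxylate | O=C1N[C@H](c2cn(S(=O)(=O)c3ccc(C)cc3)c3ccc(Br)cc23)CN1C(=O)OCc1ccccc1 | intermediate
18 | (4R)-4-(5-bromo-1-tosylindol-3-yl)imidazolidin-2-one | O=C1N[C@H](c2cn(S(=O)(=O)c3ccc(C)cc3)c3ccc(Br)cc23)CN1 | intermediate
19 | (4R)-4-(5-bromo-1-tosylindol-3-yl)-2-ethoxy-4,5-dihydro-1H-imidazol-3-ium tetrafluoroborate | CCOC1=[NH+][C@H](c2cn(S(=O)(=O)c3ccc(C)cc3)c3ccc(Br)cc23)CN1.F[B-](F)(F)F | intermediate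
20 | (4R)-4-(5-bromo-1-tosylindol-3-yl)-4,5-dihydro-1H-imidazol-2-amine | NC1=N[C@H](c2cn(S(=O)(=O)c3ccc(C)cc3)c3ccc(Br)cc23)CN1 | intermediate
21 | (4R)-4-(5-bromo-1H-indol-3-yl)-4,5-dihydro-1H-imidazol-2-amine | NC1=N[C@H](c2c[nH]c3ccc(Br)cc23)CN1 | intermediate
22 | (4R)-4-(2,5-dibromo-1H-indol-3-yl)-4,5-dihydro-1H-imidazol-2-amine | NC1=N[C@H](c2c(Br)[nH]c3ccc(Br)cc23)CN1 | target

**Step count**

Total: 11 steps. Longest linear sequence: 9 steps (steps 1, 2, 5, 6, 7, 8, 9, 10, 11 from compound 1; the branch through steps 3 and 4 is equally long).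

**Three steps most likely to fail**

Step 5. The risks are slow capture of the iminium ion by a hindered, stabilised arylacetyl enolate, erosion of facial selectivity, and epimerisation of the product through re-enolisation during a long reaction. The fallback sets out from 6 and replaces the Mannich reaction by an enolate alkylation followed by a one-carbon degradation. NaN(SiMe3)2 in THF at −78 °C should give the sodium Z-enolate F1, which is alkylated on the same face by tert-butyl bromoacetate to give tert-butyl (3S)-4-[(4S)-4-benzyl-2-oxo-1,3-oxazolidin-3-yl]-3-(5-bromo-1-tosylindol-3-yl)-4-oxobutanoate F2. TFA in CH2Cl2 frees the acid F3. (PhO)2P(O)N3 and Et3N in toluene at 80 °C convert it through the acyl azide F4 into the isocyanate F5, which has no internal N–H and is trapped by added benzyl alcohol. The fallback comes back to the route at 12.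

Step 9. The risks are incomplete or N-directed alkylation of the urea, and dealkylation of the isouronium ion by ammonia at the ethyl group, which returns the urea. The fallback sets out from 18 and exchanges oxygen for sulfur first. Lawesson's reagent in toluene at 100 °C should give (4R)-4-(5-bromo-1-tosylindol-3-yl)imidazolidine-2-thione F6. Methyl iodide in acetone alkylates sulfur to the 2-(methylsulfanyl)imidazolinium iodide F7. Ammonia in methanol at 60 °C in a sealed tube then displaces methanethiol, and basic work-up brings the sequence back to the route at 20.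

Step 11. The risks are over-oxidation (dehydrogenation of the imidazoline through a 3-bromoindolenine), addition of ring nitrogen N1 to indole C2, and polybromination. The fallback sets out from 21 and brominates a neutral, acylated guanidine. Boc2O and Et3N in CH2Cl2 should give tert-butyl (4R)-4-(5-bromo-1H-indol-3-yl)-2-[(tert-butoxycarbonyl)amino]-4,5-dihydro-1H-imidazole-1-carboxylate F8, in which N1 has no hydrogen and the guanidine is no longer basic or oxidisable. NBS in CH2Cl2 at 0 °C gives the 2,5-dibromo compound F9. TFA in CH2Cl2 followed by aqueous NaOH removes both Boc groups and comes back to the route at 22.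

**Further compounds**

F1 | step 5 | sodium (Z)-enolate of 6 | [Na+].[O-]/C(=C\c1cn(S(=O)(=O)c2ccc(C)cc2)c2ccc(Br)cc12)N1[C@@H](Cc2ccccc2)COC1=O
F2 | step 5 | tert-butyl (3S)-4-[(4S)-4-benzyl-2-oxo-1,3-oxazolidin-3-yl]-3-(5-bromo-1-tosylindol-3-yl)-4-oxobutanoate | O=C(N1[C@@H](Cc2ccccc2)COC1=O)[C@H](c1cn(S(=O)(=O)c2ccc(C)cc2)c2ccc(Br)cc12)CC(=O)OC(C)(C)C
F3 | step 5 | (3S)-4-[(4S)-4-benzyl-2-oxo-1,3-oxazolidin-3-yl]-3-(5-bromo-1-tosylindol-3-yl)-4-oxobutanoic acid | O=C(N1[C@@H](Cc2ccccc2)COC1=O)[C@H](c1cn(S(=O)(=O)c2ccc(C)cc2)c2ccc(Br)cc12)CC(=O)O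
F4 | step 5 | (3S)-4-[(4S)-4-benzyl-2-oxo-1,3-oxazolidin-3-yl]-3-(5-bromo-1-tosylindol-3-yl)-4-oxobutanoyl azide | O=C(N1[C@@H](Cc2ccccc2)COC1=O)[C@H](c1cn(S(=O)(=O)c2ccc(C)cc2)c2ccc(Br)cc12)CC(=O)N=[N+]=[N-]
F5 | step 5 | (4S)-4-benzyl-3-[(2R)-2-(5-bromo-1-tosylindol-3-yl)-3-isocyanatopropanoyl]-1,3-oxazolidin-2-one | O=C(N1[C@@H](Cc2ccccc2)COC1=O)[C@H](c1cn(S(=O)(=O)c2ccc(C)cc2)c2ccc(Br)cc12)CN=C=O
F6 | step 9 | (4R)-4-(5-bromo-1-tosylindol-3-yl)imidazolidine-2-thione | S=C1N[C@H](c2cn(S(=O)(=O)c3ccc(C)cc3)c3ccc(Br)cc23)CN1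
F7 | step 9 | (4R)-4-(5-bromo-1-tosylindol-3-yl)-2-(methylsulfanyl)-4,5-dihydro-1H-imidazol-3-ium iodide | CSC1=[NH+][C@H](c2cn(S(=O)(=O)c3ccc(C)cc3)c3ccc(Br)cc23)CN1.[I-]
F8 | step 11 | tert-butyl (4R)-4-(5-bromo-1H-indol-3-yl)-2-[(tert-butoxycarbonyl)amino]-4,5-dihydro-1H-imidazole-1-carboxylate | CC(C)(C)OC(=O)NC1=N[C@H](c2c[nH]c3ccc(Br)cc23)CN1C(=O)OC(C)(C)C
F9 | step 11 | tert-butyl (4R)-2-[(tert-butoxycarbonyl)amino]-4-(2,5-dibromo-1H-indol-3-yl)-4,5-dihydro-1H-imidazole-1-carboxylate | CC(C)(C)OC(=O)NC1=N[C@H](c2c(Br)[nH]c3ccc(Br)cc23)CN1C(=O)OC(C)(C)C
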